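The trap in the amber flask is to read its falling substrate as a reaction that simply needs more time.

the same everywhere: substrate 0.050 M

| flask | solid reagent | remark | time |
|---|---|---|---|
| amber | 0.055 M | the very flask that is asked about, followed so far |  |
| green | 0.037 M | run made earlier |  |
| flask | 0.0550 M |  | 30 h |

| run | time / h | single product / % | substrate / % |
|---|---|---|---|
| amber | 2.00 | 4.4 | 96.1 |
| amber | 6.00 | 11.8 | 83.7 |
| amber | 10.0 | 15.6 | 73.9 |
| amber | 15.0 | 15.2 | 62.5 |
| amber | 25.0 | 13.1 | 47.4 |
| amber | 30.0 | 13.3 | 42.8 |
| green | 0.250 | 0.7 | 101.9 |
| green | 0.417 | 0.7 | 99.3 |
| green | 0.667 | 0.7 | 100.1 |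
| green | 1.00 | 1.1 | 97.9 |
| green | 2.00 | 3.2 | 96.0 |
| green | 3.00 | 7.4 | 92.1 |

(readings scatter by 1 percentage point)

- epsilon: at 30 h take out 90 % of the single product then present, then wait 30 h
- eta: change nothing and wait 30 h more
- delta: at 30 h add substrate, 50.0 % of the amount charged, then wait 30 h

- given per volume of solution although it is solid: solid reagent
- what is taken out of single product is counted as made
- at the start none of the solid reagent is in solution
- additions bring no volume worth counting

- single product, in percent of the substrate first charged, at 30 h
- the remedy with the largest gain of single product, or "none" below 2 percentage points (epsilon / eta / delta / none)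
- single product present, with what was taken out counted in, in percent of the substrate first charged, after epsilon
- single product present, with what was taken out counted in, in percent of the substrate first charged, after eta

1. Between 2.00 h and 10.0 h the amber flask loses substrate at 0.00139 M h⁻¹. Between 25.0 h and 30.0 h it loses 4.60 × 10⁻⁴ M h⁻¹, so the rate has changed by a factor 0.332.

2. I replace each stretch of c(substrate) by its mean and treat the loss as pseudo-first-order. Less substrate then gives a factor 0.531, and a factor 0.625 remains, which I put down to the supply of solid reagent.

3. I count one unit of solid reagent for each unit of substrate lost and, since the balance of the readings runs short, a second unit for each unit of substrate that has gone beyond single product. The amber flask then takes up 0.00217 M h⁻¹ from 2.00 h to 6.00 h and 0.00217 M h⁻¹ from 6.00 h to 15.0 h, so one mean rate makes little error.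

4. The charge divided by that uptake gives 25.4 h. This is the delivery time, my estimate of the hour by which the charge of solid reagent has been taken up at that mean rate. The last stretch starts about then.

5. So I commit to about 13.2 % single product at 30 h, and to no remedy reaching 2 percentage points, because 30 h comes later than the delivery time.

The forecast gives 13.2 %, 18 % after epsilon, 12.7 % after eta, and epsilon as best, since “the remaining reagent regrows about 6”.

The flask gives 13.5 %, and the answer for best is none: epsilon gains 0.11 points, eta −0.018 points and delta 0.051 points, leaving 13.6 % after epsilon and 13.5 % after eta.

    substrate + partner → single product (k = 0.202 M⁻¹ min⁻¹)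
    partner + single product → double product (k = 0.789 M⁻¹ min⁻¹)
    partner + double product → tris adduct (k = 0.125 M⁻¹ min⁻¹)
    solid reagent ⇌ partner, rate k4*(cs4 - [partner]) while solid is left; crystals form when [partner] > cs4 (solubility = 32.0 mM, k = 0.00123 min⁻¹)

At 30.0 h the flask holds solid reagent 0 % of its charge and partner 1.06 × 10⁻⁴ M, and that moment comes after the delivery time of 25.4 h. Reckoned at the same uptake, a neighbouring flask with 0.014 M of solid reagent has a delivery time of 6.45 h, and at 30.0 h it holds solid reagent 0 % of its charge and substrate 79.5 % of the charge.

All runs are simulated with made-up constants.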